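**Retrosynthetic overview**
- The route rests on ring A (C1–C6): a 2-acylcyclohexane-1,3-dione unit (enol C2, acyl-bearing C3, ketone C4) bounded by quaternary C1 and fused through C5=C6 to the 2,2-dimethyl-2H-pyran (ring B, oxygen on C6). C3–C4 is therefore an acylation bond, and ring A is closed last by Dieckmann C-acylation of a C1-bound 1,3-diketone onto the ester at pyran C5.
- Ring B is made first: Knoevenagel condensation of a C1-bound β-keto ester with 3-methylbut-2-enal, then oxa-6π closure through the ketone oxygen. The diketone arm is then grown from the C1 acetyl group by aldol addition to (R)-2-methylbutanal and oxidation.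
- C1 is set in an open chain by Fráter–Seebach prenylation of a (3S)-β-hydroxy ester (Noyori hydrogenation of the alkylated acetoacetate). The ester carbon becomes the C6 arm and the carbinol carbon becomes C2.
- Ca (side-chain methine) comes from an Evans dienolate alkylation of the 3-methylbut-2-enoyl imide, carried on as an iodide. End game: desilylation, oxidation, E-selective Wittig olefination, saponification.

Key step: step 18

Remark: the side-chain alcohol is protected as its TBDPS ether so that it survives the traces of acid in the methanolic hydrogenation of step 7; enolised tricarbonyl compounds are drawn as the C2-enol tautomer.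

**Step 1**
Reactants: 1 2-[(tert-butyldiphenylsilyl)oxy]ethan-1-ol
Product: 2 2-[(tert-butyldiphenylsilyl)oxy]ethyl trifluoromethanesulfonate
Conditions: Tf2O, 2,6-lutidine, CH2Cl2, −78 °C; used at once
Reagents that add atoms: trifluoromethanesulfonic anhydride, O=S(=O)(OS(=O)(=O)C(F)(F)F)C(F)(F)F
Why: O-sulfonylation of a primary alcohol with a hindered pyridine base should give the primary triflate, an electrophile reactive enough for a stabilised imide dienolate at low temperature.

**Step 2**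
Reactants: 3 (S)-4-benzyloxazolidin-2-one; 4 3-methylbut-2-enoyl chloride
Product: 5 (S)-4-benzyl-3-(3-methylbut-2-enoyl)oxazolidin-2-one
Conditions: n-BuLi, THF, −78 °C; then 4, −78 → 0 °C
Reagents that add atoms: none
Why: N-acylation of the lithiated oxazolidinone by the acid chloride (loading of the Evans auxiliary) creates no stereocentre.

**Step 3**
Reactants: 5 senecioyl imide; 2 silyloxyethyl triflate
Product: 6 (S)-4-benzyl-3-[(2S)-2-{2-[(tert-butyldiphenylsilyl)oxy]ethyl}-3-methylbut-3-enoyl]oxazolidin-2-one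
Conditions: NaN(SiMe3)2, THF, −78 °C; then 2, −78 → −40 °C; cold AcOH quench
Reagents that add atoms: none
Why: Evans asymmetric alkylation: γ-deprotonation of the s-cis imide gives the chelated (Z)-sodium dienolate, which should be alkylated at the α-carbon on the face away from the benzyl group, moving the alkene out of conjugation (isopropenyl) and setting Ca as (S).

**Step 4**
Reactants: 6 alkylated imide
Product: 7 (2S)-2-{2-[(tert-butyldiphenylsilyl)oxy]ethyl}-3-methylbut-3-en-1-ol
Conditions: LiBH4, H2O (1 equiv), Et2O, 0 °C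
Reagents that add atoms: none
Why: Reductive cleavage of the imide by hydride attack at the exocyclic carbonyl should release the primary alcohol and the auxiliary without touching Ca, the alkene or the silyl ether.

**Step 5**
Reactants: 7 homoallylic alcohol
Product: 8 (S)-tert-butyl{[3-(iodomethyl)-4-methylpent-4-en-1-yl]oxy}diphenylsilane
Conditions: PPh3, I2, imidazole, CH2Cl2, 0 °C → rt
Reagents that add atoms: iodine, II
Why: Appel-type iodination proceeds through the alkoxyphosphonium salt and SN2 displacement at the CH2 group, so Ca is not involved.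

**Step 6**
Reactants: 8 iodide; 9 methyl acetoacetate
Product: 10 methyl (4S)-2-acetyl-4-{2-[(tert-butyldiphenylsilyl)oxy]ethyl}-5-methylhex-5-enoate (both C2 epimers)
Conditions: 9 (2.5 equiv), NaH, THF/DMF, 0 → 60 °C
Reagents that add atoms: none
Why: Acetoacetic ester C-alkylation: the soft, weakly basic sodium enolate should favour SN2 at the β-branched primary iodide over elimination, and the uncontrolled C2 centre is irrelevant because both epimers converge in step 8.

**Step 7**
Reactants: 10 alkylated acetoacetate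
Product: 11 methyl (4S)-4-{2-[(tert-butyldiphenylsilyl)oxy]ethyl}-2-[(1S)-1-hydroxyethyl]-5-methylhex-5-enoate (both C2 epimers)
Conditions: RuCl2[(S)-BINAP] (1 mol %), H2 (50 atm), MeOH, 40 °C
Reagents that add atoms: none
Why: Noyori asymmetric hydrogenation of a β-keto ester: the chelated substrate receives hydrogen on one carbonyl face, so (S)-BINAP should set the (S)-carbinol whatever the C2 configuration, while the isolated 1,1-disubstituted alkene, having no coordinating group, should stay untouched.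

**Step 8**
Reactants: 11 β-hydroxy ester; 12 prenyl bromide (1-bromo-3-methylbut-2-ene)
Product: 13 methyl (2R,4S)-4-{2-[(tert-butyldiphenylsilyl)oxy]ethyl}-2-[(1S)-1-hydroxyethyl]-5-methyl-2-(3-methylbut-2-en-1-yl)hex-5-enoate
Conditions: LiN(i-Pr)2 (2.5 equiv), THF, −78 → −20 °C; then 12, DMPU, −78 → 0 °C; AcOH quench
Reagents that add atoms: none
Why: Fráter–Seebach alkylation: both epimers of 11 give the same lithium alkoxide–enolate chelate, and the allylic bromide should enter anti to the carbinol methyl group, so the (S)-carbinol sets the quaternary C1 centre as (2R).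

**Step 9**
Reactants: 13 quaternary hydroxy ester
Product: 14 (2S,3S)-2-[(2S)-4-[(tert-butyldiphenylsilyl)oxy]-2-(prop-1-en-2-yl)butyl]-2-(3-methylbut-2-en-1-yl)butane-1,3-diol
Conditions: LiAlH4, THF, 0 °C → rt
Reagents that add atoms: none
Why: Hydride reduction of the hindered methyl ester to the primary alcohol leaves the quaternary centre, the alkenes and the silyl ether unchanged.

**Step 10**
Reactants: 14 diol
Product: 15 (2S)-2-acetyl-2-[(2S)-4-[(tert-butyldiphenylsilyl)oxy]-2-(prop-1-en-2-yl)butyl]-5-methylhex-4-enal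
Conditions: DMP (3 equiv), CH2Cl2, 0 °C → rt
Reagents that add atoms: none
Why: Dess–Martin oxidation of both hydroxyl groups under near-neutral conditions should give the keto aldehyde, which cannot epimerise because C1 carries no hydrogen.

**Step 11**
Reactants: 15 keto aldehyde; 16 methyl acetate
Product: 17 methyl (4S)-4-acetyl-4-[(2S)-4-[(tert-butyldiphenylsilyl)oxy]-2-(prop-1-en-2-yl)butyl]-3-hydroxy-7-methyloct-6-enoate (both C3 epimers)
Conditions: LiN(i-Pr)2, 16, THF, −78 °C; then 15, −78 °C; AcOH quench at −78 °C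
Reagents that add atoms: none
Why: Aldol addition of the lithium ester enolate should take the aldehyde in preference to the hindered methyl ketone at −78 °C, and the cold quench forestalls retro-aldol cleavage at the quaternary carbon; the new carbinol is oxidised in the next step.

**Step 12**
Reactants: 17 β-hydroxy ester
Product: 18 methyl (4R)-4-acetyl-4-[(2S)-4-[(tert-butyldiphenylsilyl)oxy]-2-(prop-1-en-2-yl)butyl]-7-methyl-3-oxooct-6-enoate
Conditions: DMP, CH2Cl2, 0 °C → rt
Reagents that add atoms: none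
Why: Dess–Martin oxidation of the secondary alcohol should give the β-keto ester without a nucleophilic base that could cleave the 2,2-disubstituted 1,3-dicarbonyl unit.

**Step 13**
Reactants: 18 β-keto ester; 19 3-methylbut-2-enal
Product: 21 methyl 6-{(3S)-3-[(2S)-4-[(tert-butyldiphenylsilyl)oxy]-2-(prop-1-en-2-yl)butyl]-6-methyl-2-oxohept-5-en-3-yl}-2,2-dimethyl-2H-pyran-5-carboxylate, via Knoevenagel dienone 20 (not isolated)
Conditions: ethylenediammonium diacetate (10 mol %), CH2Cl2, rt → 40 °C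
Reagents that add atoms: none
Why: Knoevenagel condensation at the only doubly activated methylene gives dienone 20, whose ketone oxygen closes ring B by oxa-6π electrocyclisation (formal [3+3] pyran synthesis); the gem-dimethyl terminus and the C5 ester should hold the product as the closed 2H-pyran, and the ester oxygen cannot take part.

**Step 14**
Reactants: 22 (R)-2-methylbutanoic acid
Product: 23 (R)-2-methylbutan-1-ol
Conditions: LiAlH4, Et2O, 0 °C → rt
Reagents that add atoms: none
Why: Hydride reduction of the carboxylic acid proceeds through the carboxylate and does not enolise Cb, so its configuration is kept.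

**Step 15**
Reactants: 23 (R)-2-methylbutan-1-ol
Product: 24 (R)-2-methylbutanal
Conditions: TEMPO (1 mol %), KBr (10 mol %), aq NaOCl, NaHCO3, CH2Cl2/H2O, 0 °C; used at once as a dried solution
Reagents that add atoms: none
Why: Oxoammonium-mediated (Anelli) oxidation at 0 °C and pH 9 is the standard way to make this aldehyde without racemising its α-centre.

**Step 16**
Reactants: 21 pyranyl methyl ketone; 24 (R)-2-methylbutanal
Product: 25 methyl 6-{(5S,9R)-5-[(2S)-4-[(tert-butyldiphenylsilyl)oxy]-2-(prop-1-en-2-yl)butyl]-8-hydroxy-2,9-dimethyl-6-oxoundec-2-en-5-yl}-2,2-dimethyl-2H-pyran-5-carboxylate (both C8 epimers)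
Conditions: LiN(i-Pr)2, THF, −78 °C; then 24, −78 °C; AcOH quench at −78 °C
Reagents that add atoms: none
Why: The acetyl group is the only enolisable site, and its kinetic lithium enolate should add to the aldehyde at −78 °C much faster than it attacks the deactivated pyran ester or racemises the aldehyde; the new carbinol is oxidised in the next step.

**Step 17**
Reactants: 25 β-hydroxy ketone
Product: 26 methyl 6-{(5S,9R)-5-[(2S)-4-[(tert-butyldiphenylsilyl)oxy]-2-(prop-1-en-2-yl)butyl]-2,9-dimethyl-6,8-dioxoundec-2-en-5-yl}-2,2-dimethyl-2H-pyran-5-carboxylate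
Conditions: DMP (1.3 equiv), CH2Cl2, 0 °C → rt
Reagents that add atoms: none
Why: Dess–Martin oxidation of a β-hydroxy ketone gives the 1,3-diketone under non-basic conditions, and the diketone enolises toward C3, not toward Cb.

**Step 18**
Reactants: 26 pyranyl diketone ester
Product: 27 (8R)-8-[(2S)-4-[(tert-butyldiphenylsilyl)oxy]-2-(prop-1-en-2-yl)butyl]-7-hydroxy-2,2-dimethyl-6-[(2R)-2-methylbutanoyl]-8-(3-methylbut-2-en-1-yl)-2H-chromen-5(8H)-one
Conditions: NaH (1.1 equiv), THF, 0 → 55 °C; then cold 1 M HCl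
Reagents that add atoms: none
Why: NaH removes one proton from C3, the methylene between the two ketones and by far the most acidic site, and the sodium diketonate attacks through C3 the carbonyl carbon of the methyl ester on pyran C5; loss of methoxide forms the C3–C4 bond and closes ring A, and the methoxide is consumed at once by deprotonating the new 2-acyl-1,3-dione, whose delocalised anion is the thermodynamic sink that should draw reversible side equilibria (O-acylation, conjugate addition to the ring-opened dienone) toward product. The closest known reaction type is the intramolecular Claisen (Dieckmann) C-acylation of a 1,3-diketone by an ester to give a 2-acylcyclohexane-1,3-dione. Ring A closes in a 6-(enolexo)-exo-trig mode, and the C5=C6 double bond of the pyran already holds the ester and C1 cis. No stereocentre is created: C3 ends enolised, and C1, Ca and Cb are not touched. The step needs chemoselectivity only, namely C3 as the nucleophile and no enolisation at Cb, which the large acidity gap between C3–H and Cb–H of the monoanion secures when about one equivalent of a non-nucleophilic base is used; no regiochemical question arises in ring B because its oxygen is already bonded to C6. Retro-Claisen cleavage at C1 is disfavoured because free methoxide does not build up in the aprotic medium.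

**Step 19**
Reactants: 27 silyl-protected bicyclic acyl-dione
Product: 28 (8R)-7-hydroxy-8-[(2S)-4-hydroxy-2-(prop-1-en-2-yl)butyl]-2,2-dimethyl-6-[(2R)-2-methylbutanoyl]-8-(3-methylbut-2-en-1-yl)-2H-chromen-5(8H)-one
Conditions: Bu4NF, AcOH (1:1), THF, rt
Reagents that add atoms: none
Why: Fluoride-mediated cleavage of the primary silyl ether under buffered conditions should leave the enolised tricarbonyl unit, the chromene and the alkenes intact.

**Step 20**
Reactants: 28 primary alcohol
Product: 29 (3S)-3-{[(8R)-7-hydroxy-2,2-dimethyl-6-[(2R)-2-methylbutanoyl]-8-(3-methylbut-2-en-1-yl)-5-oxo-5,8-dihydro-2H-chromen-8-yl]methyl}-4-methylpent-4-enal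
Conditions: DMP (1.3 equiv), CH2Cl2, 0 °C → rt; used at once
Reagents that add atoms: none
Why: Dess–Martin oxidation of the primary alcohol should stop at the aldehyde, and the fully substituted, hydrogen-bonded C3 of the acyl-dione offers no position for oxidation.

**Step 21**
Reactants: 29 aldehyde; 30 ethyl 2-(triphenyl-λ5-phosphanylidene)propanoate
Product: 31 ethyl (2E,5R)-5-{[(8R)-7-hydroxy-2,2-dimethyl-6-[(2R)-2-methylbutanoyl]-8-(3-methylbut-2-en-1-yl)-5-oxo-5,8-dihydro-2H-chromen-8-yl]methyl}-2,6-dimethylhepta-2,6-dienoate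
Conditions: 30 (3 equiv), toluene, 60 °C
Reagents that add atoms: none
Why: Wittig olefination with a stabilised α-methyl ylide should give the (E)-trisubstituted enoate under thermodynamic control; the excess allows for the equivalent of ylide that the acidic enol protonates.

**Step 22**
Reactants: 31 ethyl ester
Product: 32 (2E,5R)-5-{[(8R)-7-hydroxy-2,2-dimethyl-6-[(2R)-2-methylbutanoyl]-8-(3-methylbut-2-en-1-yl)-5-oxo-5,8-dihydro-2H-chromen-8-yl]methyl}-2,6-dimethylhepta-2,6-dienoic acid (CNP0184919.1)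
Conditions: LiOH, THF/MeOH/H2O, rt; then 1 M HCl to pH 3, 0 °C
Reagents that add atoms: lithium hydroxide, [Li+].[OH-]
Why: Saponification of the ethyl ester; the acyl-dione is present as its anion, which protects it from hydroxide and from enolisation at Cb, and cold acidification should return the enol and the acid.

**Compound list**
1 | 2-[(tert-butyldiphenylsilyl)oxy]ethan-1-ol | OCCO[Si](c1ccccc1)(c1ccccc1)C(C)(C)C | starting material
2 | 2-[(tert-butyldiphenylsilyl)oxy]ethyl trifluoromethanesulfonate | CC(C)(C)[Si](OCCOS(=O)(=O)C(F)(F)F)(c1ccccc1)c1ccccc1 | intermediate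
3 | (S)-4-benzyloxazolidin-2-one | O=C1OC[C@H](Cc2ccccc2)N1 | starting material
4 | 3-methylbut-2-enoyl chloride | CC(C)=CC(=O)Cl | starting material
5 | (S)-4-benzyl-3-(3-methylbut-2-enoyl)oxazolidin-2-one | CC(C)=CC(=O)N1[C@@H](Cc2ccccc2)COC1=O | intermediate
6 | (S)-4-benzyl-3-[(2S)-2-{2-[(tert-butyldiphenylsilyl)oxy]ethyl}-3-methylbut-3-enoyl]oxazolidin-2-one | C=C(C)[C@H](CCO[Si](c1ccccc1)(c1ccccc1)C(C)(C)C)C(=O)N1[C@@H](Cc2ccccc2)COC1=O | intermediate
7 | (2S)-2-{2-[(tert-butyldiphenylsilyl)oxy]ethyl}-3-methylbut-3-en-1-ol | C=C(C)[C@H](CCO[Si](c1ccccc1)(c1ccccc1)C(C)(C)C)CO | intermediate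
8 | (S)-tert-butyl{[3-(iodomethyl)-4-methylpent-4-en-1-yl]oxy}diphenylsilane | C=C(C)[C@H](CCO[Si](c1ccccc1)(c1ccccc1)C(C)(C)C)CI | intermediate
9 | methyl acetoacetate | CC(=O)CC(=O)OC | starting material
10 | methyl (4S)-2-acetyl-4-{2-[(tert-butyldiphenylsilyl)oxy]ethyl}-5-methylhex-5-enoate (C2 epimers) | C=C(C)[C@H](CCO[Si](c1ccccc1)(c1ccccc1)C(C)(C)C)CC(C(C)=O)C(=O)OC | intermediate
11 | methyl (4S)-4-{2-[(tert-butyldiphenylsilyl)oxy]ethyl}-2-[(1S)-1-hydroxyethyl]-5-methylhex-5-enoate (C2 epimers) | C=C(C)[C@H](CCO[Si](c1ccccc1)(c1ccccc1)C(C)(C)C)CC([C@H](C)O)C(=O)OC | intermediate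
12 | prenyl bromide (1-bromo-3-methylbut-2-ene) | CC(C)=CCBr | starting material
13 | methyl (2R,4S)-4-{2-[(tert-butyldiphenylsilyl)oxy]ethyl}-2-[(1S)-1-hydroxyethyl]-5-methyl-2-(3-methylbut-2-en-1-yl)hex-5-enoate | C=C(C)[C@H](CCO[Si](c1ccccc1)(c1ccccc1)C(C)(C)C)C[C@](CC=C(C)C)([C@H](C)O)C(=O)OC | intermediate
14 | (2S,3S)-2-[(2S)-4-[(tert-butyldiphenylsilyl)oxy]-2-(prop-1-en-2-yl)butyl]-2-(3-methylbut-2-en-1-yl)butane-1,3-diol | C=C(C)[C@H](CCO[Si](c1ccccc1)(c1ccccc1)C(C)(C)C)C[C@](CC=C(C)C)([C@H](C)O)CO | intermediate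
15 | (2S)-2-acetyl-2-[(2S)-4-[(tert-butyldiphenylsilyl)oxy]-2-(prop-1-en-2-yl)butyl]-5-methylhex-4-enal | C=C(C)[C@H](CCO[Si](c1ccccc1)(c1ccccc1)C(C)(C)C)C[C@](CC=C(C)C)(C(C)=O)C=O | intermediate
16 | methyl acetate | COC(C)=O | starting material
17 | methyl (4S)-4-acetyl-4-[(2S)-4-[(tert-butyldiphenylsilyl)oxy]-2-(prop-1-en-2-yl)butyl]-3-hydroxy-7-methyloct-6-enoate (C3 epimers) | C=C(C)[C@H](CCO[Si](c1ccccc1)(c1ccccc1)C(C)(C)C)C[C@](CC=C(C)C)(C(C)=O)C(O)CC(=O)OC | intermediate
18 | methyl (4R)-4-acetyl-4-[(2S)-4-[(tert-butyldiphenylsilyl)oxy]-2-(prop-1-en-2-yl)butyl]-7-methyl-3-oxooct-6-enoate | C=C(C)[C@H](CCO[Si](c1ccccc1)(c1ccccc1)C(C)(C)C)C[C@](CC=C(C)C)(C(C)=O)C(=O)CC(=O)OC | intermediate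
19 | 3-methylbut-2-enal | CC(C)=CC=O | starting material
20 | methyl (2E)-2-{(2R)-2-acetyl-2-[(2S)-4-[(tert-butyldiphenylsilyl)oxy]-2-(prop-1-en-2-yl)butyl]-5-methylhex-4-enoyl}-5-methylhexa-2,4-dienoate (Knoevenagel dienone, not isolated) | C=C(C)[C@H](CCO[Si](c1ccccc1)(c1ccccc1)C(C)(C)C)C[C@](CC=C(C)C)(C(C)=O)C(=O)/C(C(=O)OC)=C\C=C(C)C | intermediate
21 | methyl 6-{(3S)-3-[(2S)-4-[(tert-butyldiphenylsilyl)oxy]-2-(prop-1-en-2-yl)butyl]-6-methyl-2-oxohept-5-en-3-yl}-2,2-dimethyl-2H-pyran-5-carboxylate | C=C(C)[C@H](CCO[Si](c1ccccc1)(c1ccccc1)C(C)(C)C)C[C@](CC=C(C)C)(C(C)=O)C1=C(C(=O)OC)C=CC(C)(C)O1 | intermediate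
22 | (R)-2-methylbutanoic acid | CC[C@@H](C)C(=O)O | starting material
23 | (R)-2-methylbutan-1-ol | CC[C@@H](C)CO | intermediate
24 | (R)-2-methylbutanal | CC[C@@H](C)C=O | intermediate
25 | methyl 6-{(5S,9R)-5-[(2S)-4-[(tert-butyldiphenylsilyl)oxy]-2-(prop-1-en-2-yl)butyl]-8-hydroxy-2,9-dimethyl-6-oxoundec-2-en-5-yl}-2,2-dimethyl-2H-pyran-5-carboxylate (C8 epimers) | C=C(C)[C@H](CCO[Si](c1ccccc1)(c1ccccc1)C(C)(C)C)C[C@](CC=C(C)C)(C(=O)CC(O)[C@H](C)CC)C1=C(C(=O)OC)C=CC(C)(C)O1 | intermediate
26 | methyl 6-{(5S,9R)-5-[(2S)-4-[(tert-butyldiphenylsilyl)oxy]-2-(prop-1-en-2-yl)butyl]-2,9-dimethyl-6,8-dioxoundec-2-en-5-yl}-2,2-dimethyl-2H-pyran-5-carboxylate | C=C(C)[C@H](CCO[Si](c1ccccc1)(c1ccccc1)C(C)(C)C)C[C@](CC=C(C)C)(C(=O)CC(=O)[C@H](C)CC)C1=C(C(=O)OC)C=CC(C)(C)O1 | intermediate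
27 | (8R)-8-[(2S)-4-[(tert-butyldiphenylsilyl)oxy]-2-(prop-1-en-2-yl)butyl]-7-hydroxy-2,2-dimethyl-6-[(2R)-2-methylbutanoyl]-8-(3-methylbut-2-en-1-yl)-2H-chromen-5(8H)-one | C=C(C)[C@H](CCO[Si](c1ccccc1)(c1ccccc1)C(C)(C)C)C[C@]1(CC=C(C)C)C(O)=C(C(=O)[C@H](C)CC)C(=O)C2=C1OC(C)(C)C=C2 | intermediate
28 | (8R)-7-hydroxy-8-[(2S)-4-hydroxy-2-(prop-1-en-2-yl)butyl]-2,2-dimethyl-6-[(2R)-2-methylbutanoyl]-8-(3-methylbut-2-en-1-yl)-2H-chromen-5(8H)-one | C=C(C)[C@H](CCO)C[C@]1(CC=C(C)C)C(O)=C(C(=O)[C@H](C)CC)C(=O)C2=C1OC(C)(C)C=C2 | intermediate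
29 | (3S)-3-{[(8R)-7-hydroxy-2,2-dimethyl-6-[(2R)-2-methylbutanoyl]-8-(3-methylbut-2-en-1-yl)-5-oxo-5,8-dihydro-2H-chromen-8-yl]methyl}-4-methylpent-4-enal | C=C(C)[C@H](CC=O)C[C@]1(CC=C(C)C)C(O)=C(C(=O)[C@H](C)CC)C(=O)C2=C1OC(C)(C)C=C2 | intermediate
30 | ethyl 2-(triphenyl-λ5-phosphanylidene)propanoate | CCOC(=O)C(C)=P(c1ccccc1)(c1ccccc1)c1ccccc1 | starting material
31 | ethyl (2E,5R)-5-{[(8R)-7-hydroxy-2,2-dimethyl-6-[(2R)-2-methylbutanoyl]-8-(3-methylbut-2-en-1-yl)-5-oxo-5,8-dihydro-2H-chromen-8-yl]methyl}-2,6-dimethylhepta-2,6-dienoate | C=C(C)[C@H](C/C=C(\C)C(=O)OCC)C[C@]1(CC=C(C)C)C(O)=C(C(=O)[C@H](C)CC)C(=O)C2=C1OC(C)(C)C=C2 | intermediate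
32 | (2E,5R)-5-{[(8R)-7-hydroxy-2,2-dimethyl-6-[(2R)-2-methylbutanoyl]-8-(3-methylbut-2-en-1-yl)-5-oxo-5,8-dihydro-2H-chromen-8-yl]methyl}-2,6-dimethylhepta-2,6-dienoic acid | C=C(C)[C@H](C/C=C(\C)C(=O)O)C[C@]1(CC=C(C)C)C(O)=C(C(=O)[C@H](C)CC)C(=O)C2=C1OC(C)(C)C=C2 | target

**Step count**
Total: 22 steps. Longest linear sequence: 19 steps (steps 2–13, then 16–22).

**Steps most likely to fail**

Step 18. The diketonate may acylate the electron-rich (vinylogous carbonate) ester too slowly, which leaves time for reversible opening of the pyran to its dienone and conjugate addition to it, or for methoxide-induced retro-Claisen cleavage at C1. The fallback sets out from 21 and comes back at 27. KOt-Bu in THF generates the more nucleophilic methyl-ketone enolate of 21, which closes ring A first by the Dieckmann reaction and should give (8R)-8-[(2S)-4-[(tert-butyldiphenylsilyl)oxy]-2-(prop-1-en-2-yl)butyl]-7-hydroxy-2,2-dimethyl-8-(3-methylbut-2-en-1-yl)-2H-chromen-5(8H)-one F1. Coupling of F1 with acid 22 (DCC, DMAP, CH2Cl2) gives the enol ester (8S)-8-[(2S)-4-[(tert-butyldiphenylsilyl)oxy]-2-(prop-1-en-2-yl)butyl]-2,2-dimethyl-8-(3-methylbut-2-en-1-yl)-7-oxo-7,8-dihydro-2H-chromen-5-yl (2R)-2-methylbutanoate F2, which should rearrange in the same flask by the known DMAP-mediated O-to-C acyl shift of cyclic 1,3-dione enol esters to 27.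

Step 8. The second deprotonation of the hindered, α-branched hydroxy ester may stay incomplete, the alkoxide may undergo retro-aldol cleavage on warming, and facial selectivity may erode. The fallback sets out from 10 and comes back at 15. Condensation of 10 with tert-butyl (S)-valinate (BF3·OEt2 cat., toluene, reflux with removal of water) gives the chelated enamino ester methyl (2Z)-2-[(2S)-4-[(tert-butyldiphenylsilyl)oxy]-2-(prop-1-en-2-yl)butyl]-3-{[(2S)-1-(tert-butoxy)-3-methyl-1-oxobutan-2-yl]amino}but-2-enoate F3. Lithiation with LiN(i-Pr)2 and prenylation with 12 is the known chiral-enamine alkylation of α-alkyl β-keto esters, whose facial sense depends on the additive, so HMPA or 1,3-dioxolane is chosen to deliver the (2R) series. It gives the imine methyl (2R,4S)-2-(1-{[(2S)-1-(tert-butoxy)-3-methyl-1-oxobutan-2-yl]imino}ethyl)-4-{2-[(tert-butyldiphenylsilyl)oxy]ethyl}-5-methyl-2-(3-methylbut-2-en-1-yl)hex-5-enoate F4, hydrolysed on mild acidic work-up to methyl (2R,4S)-2-acetyl-4-{2-[(tert-butyldiphenylsilyl)oxy]ethyl}-5-methyl-2-(3-methylbut-2-en-1-yl)hex-5-enoate F5. LiAlH4 then gives (2S)-2-[(2S)-4-[(tert-butyldiphenylsilyl)oxy]-2-(prop-1-en-2-yl)butyl]-2-(3-methylbut-2-en-1-yl)butane-1,3-diol as a carbinol epimer mixture F6, which is oxidised under the conditions of step 10 to 15.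

Step 3. The stabilised sodium dienolate may react too slowly with a non-allylic triflate, so that decomposition of the triflate, γ-attack or migration of the double bond back into conjugation compete. The fallback sets out from 5 and comes back at 8. The same dienolate is alkylated with tert-butyl bromoacetate, a proven class of electrophile for imide enolates, to give tert-butyl (3S)-3-[(S)-4-benzyl-2-oxooxazolidine-3-carbonyl]-4-methylpent-4-enoate F7. LiBH4 cleaves the auxiliary to tert-butyl (3S)-3-(hydroxymethyl)-4-methylpent-4-enoate F8. PPh3/I2/imidazole gives tert-butyl (3S)-3-(iodomethyl)-4-methylpent-4-enoate F9. i-Bu2AlH (CH2Cl2, −78 → 0 °C) reduces the tert-butyl ester to (3S)-3-(iodomethyl)-4-methylpent-4-en-1-ol F10, and silylation (TBDPSCl, imidazole) gives 8.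

**Further compounds**
F1 | step 18 | (8R)-8-[(2S)-4-[(tert-butyldiphenylsilyl)oxy]-2-(prop-1-en-2-yl)butyl]-7-hydroxy-2,2-dimethyl-8-(3-methylbut-2-en-1-yl)-2H-chromen-5(8H)-one | C=C(C)[C@H](CCO[Si](c1ccccc1)(c1ccccc1)C(C)(C)C)C[C@]1(CC=C(C)C)C(O)=CC(=O)C2=C1OC(C)(C)C=C2
F2 | step 18 | (8S)-8-[(2S)-4-[(tert-butyldiphenylsilyl)oxy]-2-(prop-1-en-2-yl)butyl]-2,2-dimethyl-8-(3-methylbut-2-en-1-yl)-7-oxo-7,8-dihydro-2H-chromen-5-yl (2R)-2-methylbutanoate | C=C(C)[C@H](CCO[Si](c1ccccc1)(c1ccccc1)C(C)(C)C)C[C@]1(CC=C(C)C)C(=O)C=C(OC(=O)[C@H](C)CC)C2=C1OC(C)(C)C=C2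
F3 | step 8 | methyl (2Z)-2-[(2S)-4-[(tert-butyldiphenylsilyl)oxy]-2-(prop-1-en-2-yl)butyl]-3-{[(2S)-1-(tert-butoxy)-3-methyl-1-oxobutan-2-yl]amino}but-2-enoate | C=C(C)[C@H](CCO[Si](c1ccccc1)(c1ccccc1)C(C)(C)C)C/C(C(=O)OC)=C(\C)N[C@@H](C(C)C)C(=O)OC(C)(C)C
F4 | step 8 | methyl (2R,4S)-2-(1-{[(2S)-1-(tert-butoxy)-3-methyl-1-oxobutan-2-yl]imino}ethyl)-4-{2-[(tert-butyldiphenylsilyl)oxy]ethyl}-5-methyl-2-(3-methylbut-2-en-1-yl)hex-5-enoate | C=C(C)[C@H](CCO[Si](c1ccccc1)(c1ccccc1)C(C)(C)C)C[C@](CC=C(C)C)(C(C)=N[C@@H](C(C)C)C(=O)OC(C)(C)C)C(=O)OC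
F5 | step 8 | methyl (2R,4S)-2-acetyl-4-{2-[(tert-butyldiphenylsilyl)oxy]ethyl}-5-methyl-2-(3-methylbut-2-en-1-yl)hex-5-enoate | C=C(C)[C@H](CCO[Si](c1ccccc1)(c1ccccc1)C(C)(C)C)C[C@](CC=C(C)C)(C(C)=O)C(=O)OC
F6 | step 8 | (2S)-2-[(2S)-4-[(tert-butyldiphenylsilyl)oxy]-2-(prop-1-en-2-yl)butyl]-2-(3-methylbut-2-en-1-yl)butane-1,3-diol (C3 epimers) | C=C(C)[C@H](CCO[Si](c1ccccc1)(c1ccccc1)C(C)(C)C)C[C@](CC=C(C)C)(C(C)O)CO
F7 | step 3 | tert-butyl (3S)-3-[(S)-4-benzyl-2-oxooxazolidine-3-carbonyl]-4-methylpent-4-enoate | C=C(C)[C@H](CC(=O)OC(C)(C)C)C(=O)N1[C@@H](Cc2ccccc2)COC1=O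
F8 | step 3 | tert-butyl (3S)-3-(hydroxymethyl)-4-methylpent-4-enoate | C=C(C)[C@H](CC(=O)OC(C)(C)C)CO
F9 | step 3 | tert-butyl (3S)-3-(iodomethyl)-4-methylpent-4-enoate | C=C(C)[C@H](CC(=O)OC(C)(C)C)CI
F10 | step 3 | (3S)-3-(iodomethyl)-4-methylpent-4-en-1-ol | C=C(C)[C@H](CCO)CI
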